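**Retrosynthetic overview**

- Feature: ring A (C4a, C5–C8, C8a; O1 on C8a, OH on C5, OMe on C6 and C7) and ring B (C1'–C6'; OH on C6', OMe on C2', C3', C4') are the same 2-oxy-4,5,6-trimethoxyphenyl unit. Cutting C4–C4a and C2–C1' therefore unfolds the C2–C3–C4 bridge to a symmetric 1,3-diaryl-propane-1,3-dione.
- Target 11 ⇐ peri-selective 5-O-demethylation of 6'-hydroxy-hexamethoxyflavone 9 ⇐ cyclodehydration (O1–C2, ring C) of bis-phenol diketone 7 ⇐ hydrogenolysis of dibenzyl diketone 6.
- 6 ⇐ double Friedel–Crafts acylation of two molecules of benzyl ether 3 by malonyl dichloride 4 (both aryl–CO bonds in one operation); 3 ⇐ 3,4,5-trimethoxyphenol 1 + benzyl bromide 2.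
- Ring order: rings A and B come intact from 1; ring C is the only ring made (step 4). Either phenol of 7 closes to the same flavone, so no regioisomer can arise.

Key step: step 2

Remark: the target has no stereocentre; hemiketal 8 and the fallback aldol F4 are racemic and lose their stereocentre in the next operation. Boron intermediate 10 is drawn with covalent O–B bonds only, the dative contact to the C4 carbonyl being left out.

**Route**

Step 1
Reactants: 1 3,4,5-trimethoxyphenol; 2 benzyl bromide
Product: 3 1-(benzyloxy)-3,4,5-trimethoxybenzene
Conditions: BnBr (1.1 equiv), K2CO3 (1.5 equiv), DMF, rt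
Reagents that add atoms: benzyl bromide, BrCc1ccccc1
Why: Williamson O-alkylation of the phenoxide (SN2 at the benzylic carbon); the phenol is the only acidic site of 1.

Step 2
Reactants: 3 1-(benzyloxy)-3,4,5-trimethoxybenzene (two molecules enter the product; 3 equiv used, the excess to be recovered); 4 malonyl dichloride
Product: 6 1,3-bis[2-(benzyloxy)-4,5,6-trimethoxyphenyl]propane-1,3-dione, via keto acid chloride 5 (not isolated)
Conditions: 4 added slowly to 3 (3 equiv) + SnCl4 (2.2 equiv), CH2Cl2, −40 → −10 °C; then cold 1 M HCl
Reagents that add atoms: malonyl dichloride, O=C(Cl)CC(=O)Cl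
Why: SnCl4 polarises one C–Cl bond of 4 to an acylium-type electrophile, which is attacked by C2 of 3 (electrophilic aromatic substitution at a carbon flanked by OBn and OMe and para to a third OMe, a phloroglucinol-like site) to give keto acid chloride 5; its remaining COCl, activated directly or as the derived aroylketene, then acylates a second molecule of 3, so that C4–C4a and C2–C1' of the future flavone are formed in one operation. The closest known reaction type is the Friedel–Crafts diacylation of alkoxybenzenes with malonyl dichloride to 1,3-diaryl-1,3-diketones. No ring closes and no stereocentre is formed. Regioselectivity is not at stake because the two free ring positions of 3 are homotopic, and being meta to each other they cannot be bridged by one malonyl unit to an indane-1,3-dione. What is needed is chemoselectivity: the second intermolecular C-acylation must be faster than attack of the ortho oxygen of 5 on its own acid chloride (loss of benzyl, 4-hydroxycoumarin), which the excess of 3 present during slow addition of 4, the low temperature and the benzyl ether in place of a free phenol should secure. SnCl4 at low temperature is chosen over AlCl3 so that the benzyl ethers and the methoxy groups ortho to the new ketones are not cleaved.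

Step 3
Reactants: 6 1,3-bis[2-(benzyloxy)-4,5,6-trimethoxyphenyl]propane-1,3-dione
Product: 7 1,3-bis(2-hydroxy-4,5,6-trimethoxyphenyl)propane-1,3-dione
Conditions: H2 (1 atm), 10% Pd/C, EtOAc–MeOH, rt
Reagents that add atoms: none
Why: catalytic hydrogenolysis of the two benzyl aryl ethers should leave the methyl ethers and the hindered, doubly ortho-substituted aryl ketones untouched at ambient pressure; 7 may partly close to hemiketal 8, which is equally competent in step 4.

Step 4
Reactants: 7 1,3-bis(2-hydroxy-4,5,6-trimethoxyphenyl)propane-1,3-dione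
Product: 9 2-(6-hydroxy-2,3,4-trimethoxyphenyl)-5,6,7-trimethoxy-4H-chromen-4-one, via 2-hydroxyflavanone hemiketal 8 (not isolated)
Conditions: conc. H2SO4 (cat.), AcOH, 90 °C
Reagents that add atoms: none
Why: acid-catalysed cyclodehydration of a 1-(2-hydroxyaryl)-1,3-diketone (the closing stage of a Baker–Venkataraman flavone synthesis): one phenol adds 6-exo-trig to the distal protonated carbonyl to give hemiketal 8, and loss of water gives the aromatic 4-pyranone; the symmetry of 7 means either phenol leads to the same flavone 9, the other remaining as the 6'-OH.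

Step 5
Reactants: 9 2-(6-hydroxy-2,3,4-trimethoxyphenyl)-5,6,7-trimethoxy-4H-chromen-4-one
Product: 11 5,6'-dihydroxy-6,7,2',3',4'-pentamethoxyflavone, via bis(dichloroboryloxy)flavone 10 (not isolated)
Conditions: BCl3 (3 equiv, 1 M in CH2Cl2), CH2Cl2, −78 → 0 °C; then ice-water
Reagents that add atoms: none
Why: chelation-controlled Lewis-acid ether cleavage: BCl3 bound to the C4 carbonyl forms a six-membered chelate with the peri 5-OMe oxygen and chloride removes that methyl by SN2, while the 6'-OH is only converted to an aryloxydichloroborane and the other five methoxy groups have no neighbouring carbonyl; aqueous work-up hydrolyses both O–B bonds of 10.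

**Compound list**

1 | 3,4,5-trimethoxyphenol | COc1cc(O)cc(OC)c1OC | starting material
2 | benzyl bromide | BrCc1ccccc1 | starting material
3 | 1-(benzyloxy)-3,4,5-trimethoxybenzene | COc1cc(OCc2ccccc2)cc(OC)c1OC | intermediate
4 | malonyl dichloride | O=C(Cl)CC(=O)Cl | starting material
5 | 3-[2-(benzyloxy)-4,5,6-trimethoxyphenyl]-3-oxopropanoyl chloride (not isolated) | COc1cc(OCc2ccccc2)c(C(=O)CC(=O)Cl)c(OC)c1OC | intermediate
6 | 1,3-bis[2-(benzyloxy)-4,5,6-trimethoxyphenyl]propane-1,3-dione | COc1cc(OCc2ccccc2)c(C(=O)CC(=O)c2c(OCc3ccccc3)cc(OC)c(OC)c2OC)c(OC)c1OC | intermediate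
7 | 1,3-bis(2-hydroxy-4,5,6-trimethoxyphenyl)propane-1,3-dione | COc1cc(O)c(C(=O)CC(=O)c2c(O)cc(OC)c(OC)c2OC)c(OC)c1OC | intermediate
8 | 2-hydroxy-2-(2-hydroxy-4,5,6-trimethoxyphenyl)-5,6,7-trimethoxy-2,3-dihydro-4H-chromen-4-one (racemic, not isolated) | COc1cc(O)c(C2(O)CC(=O)c3c(OC)c(OC)c(OC)cc3O2)c(OC)c1OC | intermediate
9 | 2-(6-hydroxy-2,3,4-trimethoxyphenyl)-5,6,7-trimethoxy-4H-chromen-4-one (6'-hydroxy-5,6,7,2',3',4'-hexamethoxyflavone) | COc1cc(O)c(-c2cc(=O)c3c(OC)c(OC)c(OC)cc3o2)c(OC)c1OC | intermediate
10 | 5,6'-bis(dichloroboryloxy)-6,7,2',3',4'-pentamethoxyflavone (not isolated) | COc1cc(OB(Cl)Cl)c(-c2cc(=O)c3c(OB(Cl)Cl)c(OC)c(OC)cc3o2)c(OC)c1OC | intermediate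
11 | 5,6'-dihydroxy-6,7,2',3',4'-pentamethoxyflavone | COc1cc(O)c(-c2cc(=O)c3c(O)c(OC)c(OC)cc3o2)c(OC)c1OC | target

**Step count**

Total step count: 5. Longest linear sequence: 5 steps (1 → 3 → 6 → 7 → 9 → 11).

**Steps most likely to fail**

1. Step 2. The risks are three:
- the monoacylated acid chloride may close onto its ortho oxygen with loss of benzyl before a second arene arrives;
- the Lewis acid may strip benzyl groups;
- the enolised product may be C-acylated further.

The fallback builds the same diketone one aryl–carbon bond at a time, setting out from 1 and 3 and returning at 6. Phenol 1 is C-acetylated ortho to the hydroxyl (AcOH, BF3·OEt2, 90 °C) to 1-(6-hydroxy-2,3,4-trimethoxyphenyl)ethanone F1. This is benzylated (2, K2CO3, DMF) to 1-[2-(benzyloxy)-4,5,6-trimethoxyphenyl]ethanone F2. In parallel, 3 is formylated under Vilsmeier–Haack conditions (POCl3, DMF, 0 °C → rt, then aqueous NaOAc) to 2-(benzyloxy)-4,5,6-trimethoxybenzaldehyde F3. The lithium enolate of F2 (LiN(iPr)2, THF, −78 °C) is added to F3 to give racemic 1,3-bis[2-(benzyloxy)-4,5,6-trimethoxyphenyl]-3-hydroxypropan-1-one F4. Oxidation of the carbinol with 2-iodoxybenzoic acid (EtOAc, 75 °C) should then deliver 6, where the route is rejoined.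

2. Step 5. Once the boron sits on O5 it can bridge to the neighbouring 6-methoxy oxygen and remove a second methyl, or the 6'-aryloxyborane may sequester reagent and leave the cleavage incomplete. The fallback abandons the Lewis-acid chelate for a Brønsted-acid peri-demethylation, setting out from 9 and returning at 11. Flavone 9 is heated in concentrated HCl–EtOH at reflux. The protonated C4 carbonyl, hydrogen-bonded to O5, activates only that O-methyl toward chloride, and no bridging to O6 is available, so the reaction should stop at the 5-hydroxy stage. No compound outside the list is made (F0).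

3. Step 3. Hydrogenolysis may stall through catalyst poisoning by tin residues carried over from step 2, or the enolised diketone or the benzylic ketones may be reduced. The fallback replaces hydrogenolysis by acidolysis and merges it with ring closure, setting out from 6 and returning at 9. Diketone 6 is treated with 33% HBr in AcOH at rt: the benzyl aryl ethers are cleaved by bromide at the benzylic carbon, and the freed phenols cyclodehydrate in the same medium through 7 and 8 to flavone 9. Any 5-O-demethylation that sets in only leads on toward 11. No compound outside the list is made (F0).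

**Further compounds**

F1 | step 2 | 1-(6-hydroxy-2,3,4-trimethoxyphenyl)ethanone | CC(=O)c1c(O)cc(OC)c(OC)c1OC
F2 | step 2 | 1-[2-(benzyloxy)-4,5,6-trimethoxyphenyl]ethanone | CC(=O)c1c(OCc2ccccc2)cc(OC)c(OC)c1OC
F3 | step 2 | 2-(benzyloxy)-4,5,6-trimethoxybenzaldehyde | O=Cc1c(OCc2ccccc2)cc(OC)c(OC)c1OC
F4 | step 2 | 1,3-bis[2-(benzyloxy)-4,5,6-trimethoxyphenyl]-3-hydroxypropan-1-one (racemic) | COc1cc(OCc2ccccc2)c(C(=O)CC(O)c2c(OCc3ccccc3)cc(OC)c(OC)c2OC)c(OC)c1OC
F0 | step 5 | none | none
F0 | step 3 | none | none
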